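## Retrosynthetic overview

1. Germacrane numbering: C1=C2 is the dihydrofuran alkene, C3 the hemiketal carbon, C4=C5 the ring alkene (C15 methyl on C4), C6 the lactone O–CH, C7 the ring fusion, C8 the ester carbinol, C9 a CH2, C10 the ether carbon (C14 methyl), C11=C13 the methylene and C12 the lactone carbonyl. The plan rests on C3, the atom shared by the ten-membered carbocycle C1–C10 and the 2,5-dihydrofuran (O, C3, C2, C1, C10). It carries two oxygens and only the alkenyl carbons C2 and C4, so it is a masked divinyl-ketone carbonyl that CO can deliver.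
2. The last disconnection is the C8–O ester: acid 35, with its allylic acetate, is attached only after all palladium chemistry. The key disconnection breaks O10–C3, C2–C3 and C3–C4, leading back to the seco C4 iodide/C2 stannane 24 and CO 25.
3. The seco compound is cut at C7–C8. This is a BF3-promoted SE2' addition of stannylmethylbutenolide 21 (fragment 2: C4–C7, C11–C13, C15) to aldehyde 9 (fragment 1: C8–C10, C1, C2, C14).
4. Stereocontrol: C10 comes from Sharpless epoxidation and C6 from a lipase resolution. C7 and C8 are relayed from C6 in the fragment union, and C3 is relayed from C10 through the bridge. Both Z-alkenyl units come from hydroxyl-directed trans-hydroalumination.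
5. Ring order: the lactone ring is made first, as a butenolide by ring-closing metathesis (step 11). The ten-membered carbocycle and the dihydrofuran then form together in step 16.

Key step: step 16

Assumption: commercial 1 and 29 are used as the pure E isomers, and the lipase of step 9 shows its normal preference for acylating the R alcohol (large group iodopropenyl, medium group vinyl).

## Route

### Fragment 1 (steps 1–5)

Step 1
Reactants: 1 (E)-3-methylpent-2-en-4-yn-1-ol
Product: 2 [(2S,3S)-3-ethynyl-3-methyloxiran-2-yl]methanol
Conditions: Ti(OiPr)4 (10 mol %), L-(+)-diethyl tartrate (12 mol %), t-BuOOH, 4 Å MS, CH2Cl2, −20 °C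
Reagents that add atoms: tert-butyl hydroperoxide, CC(C)(C)OO
Why: Sharpless asymmetric epoxidation, in which the titanium L-tartrate complex oxidises the E-allylic alcohol in the same facial sense as other 3-methyl E-allylic alcohols to give the 2S,3S epoxide, which sets C10 (the centre at C9 is removed in step 2) and leaves the alkyne untouched.

Step 2
Reactants: 2 [(2S,3S)-3-ethynyl-3-methyloxiran-2-yl]methanol
Product: 5 (3R,4Z)-5-iodo-3-methylpent-4-ene-1,3-diol, via alkynediol alkoxide 3 (not isolated), via cyclic alkenylalanate 4 (not isolated)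
Conditions: NaAlH2(OCH2CH2OMe)2 (3.5 equiv), THF, 0 °C to rt; EtOAc, 0 °C; I2, THF, −78 to 0 °C; aq potassium sodium tartrate
Reagents that add atoms: iodine, [I][I]
Why: Hydroxyl-directed hydride opening of the 2,3-epoxy alcohol at C9 leaves the C10–O bond and hence C10 intact, the tertiary propargylic alkoxide so formed then directs trans-hydroalumination of the alkyne, and iodinolysis of the five-membered alkenylalanate with retention gives the Z-iodide.

Step 3
Reactants: 5 (3R,4Z)-5-iodo-3-methylpent-4-ene-1,3-diol
Product: 6 (1Z,3R)-1-iodo-3-methyl-3,5-bis(triethylsilyloxy)pent-1-ene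
Conditions: TESOTf (2.5 equiv), 2,6-lutidine, CH2Cl2, −78 to 0 °C
Reagents that add atoms: triethylsilyl trifluoromethanesulfonate, CC[Si](CC)(CC)OS(=O)(=O)C(F)(F)F
Why: Silyl triflate silylation is reactive enough for the tertiary allylic hydroxyl, and the hindered base prevents ionisation or elimination at C10.

Step 4
Reactants: 6 (1Z,3R)-1-iodo-3-methyl-3,5-bis(triethylsilyloxy)pent-1-ene
Product: 8 (1Z,3R)-3-methyl-3,5-bis(triethylsilyloxy)-1-(tributylstannyl)pent-1-ene, via Z-alkenyllithium 7 (not isolated)
Conditions: t-BuLi (2.1 equiv), Et2O, −78 °C; Bu3SnCl, −78 °C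
Reagents that add atoms: tributyltin chloride, CCCC[Sn](Cl)(CCCC)CCCC
Why: Iodine–lithium exchange and stannylation both proceed with retention of alkene geometry, and diethyl ether at −78 °C with immediate trapping keeps the Z-γ-silyloxy alkenyllithium from 1,4 oxygen-to-carbon silyl migration.

Step 5
Reactants: 8 (1Z,3R)-3-methyl-3,5-bis(triethylsilyloxy)-1-(tributylstannyl)pent-1-ene
Product: 9 (3R,4Z)-3-methyl-3-(triethylsilyloxy)-5-(tributylstannyl)pent-4-enal
Conditions: (COCl)2, DMSO, CH2Cl2, −78 to −40 °C; Et3N, −78 to 0 °C
Reagents that add atoms: none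
Why: Swern oxidation applied directly to the silyl ether, in which the activated sulfonium salt attacks only the unhindered primary triethylsilyl ether so that deprotection and oxidation happen in one operation while the tertiary silyl ether and the alkenylstannane persist.

### Fragment 2 (steps 6–12)

Step 6
Reactants: 10 but-2-yn-1-ol
Product: 12 (Z)-3-iodobut-2-en-1-ol, via cyclic alkenylalanate 11 (not isolated)
Conditions: NaAlH2(OCH2CH2OMe)2 (1.5 equiv), THF, 0 °C to rt; EtOAc, 0 °C; I2, THF, −78 °C
Reagents that add atoms: iodine, [I][I]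
Why: Hydroxyl-directed trans-hydroalumination places aluminium on the distal alkyne carbon within a five-membered chelate, and iodinolysis with retention gives the iodide cis to the carbinol carbon, which is the C4=C5 geometry of the target.

Step 7
Reactants: 12 (Z)-3-iodobut-2-en-1-ol
Product: 13 (Z)-3-iodobut-2-enal
Conditions: MnO2, CH2Cl2, rt, dark, used at once
Reagents that add atoms: none
Why: Allylic alcohol oxidation with MnO2 is neutral and heterogeneous, so the isomerisation-prone Z-β-iodoenal is obtained without acid or base contact.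

Step 8
Reactants: 13 (Z)-3-iodobut-2-enal; 14 vinylmagnesium bromide
Product: 15 racemic (4Z)-5-iodohexa-1,4-dien-3-ol
Conditions: THF, −78 °C; sat aq NH4Cl
Reagents that add atoms: none
Why: Grignard 1,2-addition to the aldehyde is much faster at −78 °C than conjugate attack or iodine–magnesium exchange, and it brings in C7 without any stereocontrol at C6 at this point.

Step 9
Reactants: 15 racemic (4Z)-5-iodohexa-1,4-dien-3-ol
Product: 16 (3S,4Z)-5-iodohexa-1,4-dien-3-ol
Conditions: Novozym 435 (immobilised Candida antarctica lipase B), vinyl acetate, MTBE, 30 °C, stopped just past half conversion; chromatography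
Reagents that add atoms: none
Why: Lipase-catalysed kinetic resolution by irreversible transesterification, in which the enzyme acetylates the R alcohol according to the usual size rule for secondary alcohols and leaves the required S alcohol, which fixes C6 before the lactone ring exists and so avoids any configurationally labile γ-formylbutenolide.

Step 10
Reactants: 16 (3S,4Z)-5-iodohexa-1,4-dien-3-ol; 17 2-(bromomethyl)acrylic acid
Product: 18 (3S,4Z)-5-iodohexa-1,4-dien-3-yl 2-(bromomethyl)acrylate
Conditions: DCC, DMAP (5 mol %), CH2Cl2, 0 °C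
Reagents that add atoms: none
Why: Steglich esterification acylates on oxygen with retention at C6 and brings in C13 already functionalised, and a low DMAP loading at 0 °C limits attack of the catalyst on the allylic bromide.

Step 11
Reactants: 18 (3S,4Z)-5-iodohexa-1,4-dien-3-yl 2-(bromomethyl)acrylate
Product: 19 (5S)-3-(bromomethyl)-5-[(1Z)-2-iodoprop-1-en-1-yl]furan-2(5H)-one
Conditions: second-generation Grubbs catalyst (5 mol %), CH2Cl2 (5 mM), reflux
Reagents that add atoms: none
Why: Ring-closing metathesis, in which the ruthenium alkylidene forms at the monosubstituted vinyl group and closes onto the 1,1-disubstituted acrylate to give the five-membered butenolide with loss of ethylene, while the trisubstituted iodoalkene is too hindered and deactivated to take part.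

Step 12
Reactants: 19 (5S)-3-(bromomethyl)-5-[(1Z)-2-iodoprop-1-en-1-yl]furan-2(5H)-one
Product: 21 (5S)-5-[(1Z)-2-iodoprop-1-en-1-yl]-3-[(tributylstannyl)methyl]furan-2(5H)-one, via allylzinc bromide 20 (not isolated)
Conditions: Zn dust, Bu3SnCl (both present from the start), THF, 0 °C to rt
Reagents that add atoms: tributyltin chloride, CCCC[Sn](Cl)(CCCC)CCCC
Why: Barbier-type stannylation of an allylic bromide, in which zinc inserts only into the allylic C–Br bond (alkenyl iodides are inert to zinc dust at this temperature) and the non-basic allylzinc is trapped by the bulky tin chloride at the unhindered C13 terminus, which is also the more stable allylstannane (primary C–Sn bond, endocyclic conjugated alkene).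

### Fragment union and seco compound (steps 13–15)

Step 13
Reactants: 9 (3R,4Z)-3-methyl-3-(triethylsilyloxy)-5-(tributylstannyl)pent-4-enal; 21 (5S)-5-[(1Z)-2-iodoprop-1-en-1-yl]-3-[(tributylstannyl)methyl]furan-2(5H)-one
Product: 22 (4R,5S)-4-[(1R,3R,4Z)-1-hydroxy-3-methyl-3-(triethylsilyloxy)-5-(tributylstannyl)pent-4-en-1-yl]-5-[(1Z)-2-iodoprop-1-en-1-yl]-3-methylideneoxolan-2-one
Conditions: BF3·OEt2 (1.5 equiv), CH2Cl2, −78 °C; aq NaHCO3
Reagents that add atoms: none
Why: Lewis-acid-promoted SE2' addition of a 2-acylallylstannane to an aldehyde, in which C7 attacks the BF3-bound aldehyde on the butenolide face opposite the C6 iodopropenyl group (C6/C7 trans), the open antiperiplanar transition state places O8 syn to C6 as the target requires, the 1,3-anti preference of the β-silyloxy aldehyde acts in the same sense, and the far less nucleophilic alkenylstannane stays out of the reaction.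

Step 14
Reactants: 22 the C8 alcohol of step 13
Product: 23 (4S,5S)-4-[(1R,3R,4Z)-1-(tert-butyldimethylsilyloxy)-3-methyl-3-(triethylsilyloxy)-5-(tributylstannyl)pent-4-en-1-yl]-5-[(1Z)-2-iodoprop-1-en-1-yl]-3-methylideneoxolan-2-one
Conditions: TBSOTf, 2,6-lutidine, CH2Cl2, −78 to 0 °C
Reagents that add atoms: tert-butyldimethylsilyl trifluoromethanesulfonate, CC(C)(C)[Si](C)(C)OS(=O)(=O)C(F)(F)F
Why: Silyl triflate silylation caps the hindered C8 hydroxyl under non-nucleophilic buffered conditions, which blocks translactonisation to C12 and later attack of O8 on the acylpalladium (the C7 descriptor changes only because of ligand priorities).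

Step 15
Reactants: 23 the bis-silyl ether of step 14
Product: 24 (4S,5S)-4-[(1R,3R,4Z)-1-(tert-butyldimethylsilyloxy)-3-hydroxy-3-methyl-5-(tributylstannyl)pent-4-en-1-yl]-5-[(1Z)-2-iodoprop-1-en-1-yl]-3-methylideneoxolan-2-one
Conditions: PPTS (cat), MeOH/CH2Cl2, 0 °C
Reagents that add atoms: none
Why: Acid-catalysed methanolysis distinguishes the silyl groups by their intrinsic lability, the triethylsilyl ether being cleaved far faster than the tert-butyldimethylsilyl ether, and the weak acid at 0 °C is too mild for protodestannylation or ionisation at C10.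

### Key step and endgame (steps 16–22)

Step 16
Reactants: 24 the seco C4 iodide/C2 Z-stannane with free C10 hydroxyl; 25 carbon monoxide
Product: 27 (3R,6R,7S,8R,10R)-8-(tert-butyldimethylsilyloxy)-3-hydroxy-3,10-epoxygermacra-1,4Z,11(13)-trien-12,6-olide, via ten-membered dienone 26 (not isolated)
Conditions: Pd2(dba)3 (10 mol %), AsPh3 (40 mol %), CO (3 atm), NMP, 40 °C, syringe-pump addition of 24 to a final 1 mM
Reagents that add atoms: none
Why: Zerovalent palladium inserts into the C4–I bond with retention, CO inserts to give the C3 acyl complex of divalent palladium (C3–C4 formed), the Z-alkenylstannane hands C2 over to palladium and reductive elimination forms C2–C3. The closest known reaction type is the intramolecular carbonylative Stille coupling of alkenyl halides or triflates with alkenylstannanes, an established entry to macrocyclic divinyl ketones. The ten-membered carbocycle closes end to end by reductive elimination from an eleven-membered acyl(alkenyl)palladacycle, and the 2,5-dihydrofuran then closes by 5-exo-trig addition of the C10 hydroxyl to the C3 carbonyl of the Z-γ-hydroxy-enone 26. C3 is the only new stereocentre and is controlled by C10, because the oxygen bridge can span the ring only when C4 and C9 sit on the same face of the five-membered ring, which leaves the C3 hydroxyl cis to the C10 methyl group (3R). The step needs CO insertion to outrun direct C2–C4 coupling and ring closure to outrun oligomerisation: the first is secured by the strain of the alternative nine-membered diene together with CO overpressure and the weakly donating AsPh3, the second by slow addition at high dilution and by the two Z alkenes and the trans-lactone, which already bend the chain ends toward each other. The neutral medium spares the methylene lactone, the silyl ether keeps O8 away from the acylpalladium, and hemiketal formation withdraws the strained cross-conjugated dienone from further palladium or Michael chemistry.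

Step 17
Reactants: 27 the 8-O-silyl tricyclic hemiketal
Product: 28 (3R,6R,7R,8R,10R)-3,8-dihydroxy-3,10-epoxygermacra-1,4Z,11(13)-trien-12,6-olide
Conditions: HF·pyridine, pyridine, THF, 0 °C to rt
Reagents that add atoms: none
Why: Fluoride-mediated desilylation under buffered, non-basic and alcohol-free conditions frees O8 without alkoxide-induced translactonisation, Michael addition to C13 or exchange at the hemiketal.

Step 18
Reactants: 29 (E)-but-2-enal
Product: 31 (Z)-2-bromobut-2-enal, via 2,3-dibromobutanal 30 (not isolated)
Conditions: Br2, CH2Cl2, 0 °C; Et3N, 0 °C to rt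
Reagents that add atoms: bromine, BrBr
Why: Bromination followed by dehydrobromination through the acidic α-hydrogen gives the more stable α-bromoenal with the methyl group trans to the formyl group and therefore cis to bromine.

Step 19
Reactants: 31 (Z)-2-bromobut-2-enal
Product: 32 (Z)-2-bromobut-2-en-1-ol
Conditions: NaBH4, CeCl3·7H2O, MeOH, 0 °C
Reagents that add atoms: none
Why: Luche reduction delivers hydride 1,2 to the enal and touches neither the alkenyl bromide nor the alkene geometry.

Step 20
Reactants: 32 (Z)-2-bromobut-2-en-1-ol
Product: 34 (Z)-2-(hydroxymethyl)but-2-enoic acid, via dilithio alkoxide 33 (not isolated)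
Conditions: t-BuLi (3.1 equiv), Et2O, −78 °C; CO2 (g); 1 M HCl
Reagents that add atoms: carbon dioxide, O=C=O
Why: Bromine–lithium exchange on the lithium alkoxide and carboxylation both occur with retention, so the carboxyl group takes the place of bromine cis to the methyl group, which is the less stable angelate-type geometry that condensation routes do not give.

Step 21
Reactants: 34 (Z)-2-(hydroxymethyl)but-2-enoic acid
Product: 35 (Z)-2-(acetoxymethyl)but-2-enoic acid
Conditions: Ac2O, pyridine, CH2Cl2, 0 °C to rt; aq work-up
Reagents that add atoms: acetic anhydride, CC(=O)OC(C)=O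
Why: O-acetylation of the primary allylic alcohol, any mixed carboxylic anhydride being hydrolysed again in the aqueous work-up.

Step 22
Reactants: 28 the C8 alcohol; 35 (Z)-2-(acetoxymethyl)but-2-enoic acid
Product: 37 target CNP0256971.1 (3R,6R,7R,8R,10R)-8-[(Z)-2-(acetoxymethyl)but-2-enoyloxy]-3-hydroxy-3,10-epoxygermacra-1,4Z,11(13)-trien-12,6-olide, via mixed anhydride 36 (not isolated)
Conditions: 35, 2,4,6-Cl3C6H2COCl, Et3N, toluene, rt; then 28, toluene, 70 °C, no DMAP
Reagents that add atoms: none
Why: Yamaguchi-type mixed-anhydride esterification run without a nucleophilic catalyst, the stereoconservative protocol used for angelate-type acids, so that neither Z-to-E isomerisation nor SN2' loss of the allylic acetate is triggered, the secondary O8 attacks the unhindered acyl carbon with retention at C8, and the tertiary hemiketal hydroxyl at C3 is too hindered to compete.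

## Compound list

1 | (E)-3-methylpent-2-en-4-yn-1-ol | C#C/C(C)=C/CO | starting material
2 | [(2S,3S)-3-ethynyl-3-methyloxiran-2-yl]methanol | C#C[C@]1(C)O[C@H]1CO | intermediate
3 | (3R)-3-methylpent-4-yne-1,3-diol, present as its aluminium alkoxide, not isolated | C#C[C@](C)(O)CCO | intermediate
4 | cyclic Z-alkenylalanate (sodium salt, primary oxygen drawn as OH), not isolated | [Na+].COCCO[Al-]1(OCCOC)C=C[C@@](C)(CCO)O1 | intermediate
5 | (3R,4Z)-5-iodo-3-methylpent-4-ene-1,3-diol | OCC[C@@](C)(O)/C=C\I | intermediate
6 | (1Z,3R)-1-iodo-3-methyl-3,5-bis(triethylsilyloxy)pent-1-ene | CC[Si](CC)(CC)OCC[C@@](C)(O[Si](CC)(CC)CC)/C=C\I | intermediate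
7 | Z-alkenyllithium from 6, not isolated | CC[Si](CC)(CC)OCC[C@@](C)(O[Si](CC)(CC)CC)/C=C\[Li] | intermediate
8 | (1Z,3R)-3-methyl-3,5-bis(triethylsilyloxy)-1-(tributylstannyl)pent-1-ene | CC[Si](CC)(CC)OCC[C@@](C)(O[Si](CC)(CC)CC)/C=C\[Sn](CCCC)(CCCC)CCCC | intermediate
9 | (3R,4Z)-3-methyl-3-(triethylsilyloxy)-5-(tributylstannyl)pent-4-enal | O=CC[C@@](C)(O[Si](CC)(CC)CC)/C=C\[Sn](CCCC)(CCCC)CCCC | intermediate
10 | but-2-yn-1-ol | CC#CCO | starting material
11 | cyclic alkenylalanate from 10 (sodium salt), not isolated | [Na+].COCCO[Al-]1(OCCOC)OCC=C1C | intermediate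
12 | (Z)-3-iodobut-2-en-1-ol | C/C(I)=C/CO | intermediate
13 | (Z)-3-iodobut-2-enal | C/C(I)=C/C=O | intermediate
14 | vinylmagnesium bromide | C=C[Mg]Br | starting material
15 | racemic (4Z)-5-iodohexa-1,4-dien-3-ol | C=CC(O)/C=C(/C)I | intermediate
16 | (3S,4Z)-5-iodohexa-1,4-dien-3-ol | C=C[C@H](O)/C=C(/C)I | intermediate
17 | 2-(bromomethyl)acrylic acid | C=C(CBr)C(=O)O | starting material
18 | (3S,4Z)-5-iodohexa-1,4-dien-3-yl 2-(bromomethyl)acrylate | C=C[C@H](OC(=O)C(=C)CBr)/C=C(/C)I | intermediate
19 | (5S)-3-(bromomethyl)-5-[(1Z)-2-iodoprop-1-en-1-yl]furan-2(5H)-one | O=C1O[C@H](/C=C(/C)I)C=C1CBr | intermediate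
20 | allylzinc bromide from 19, not isolated | O=C1O[C@H](/C=C(/C)I)C=C1C[Zn]Br | intermediate
21 | (5S)-5-[(1Z)-2-iodoprop-1-en-1-yl]-3-[(tributylstannyl)methyl]furan-2(5H)-one | O=C1O[C@H](/C=C(/C)I)C=C1C[Sn](CCCC)(CCCC)CCCC | intermediate
22 | seco C8 alcohol, C10 triethylsilyl ether (6S,7R,8R,10R) | C=C1C(=O)O[C@H](/C=C(/C)I)[C@H]1[C@H](O)C[C@@](C)(O[Si](CC)(CC)CC)/C=C\[Sn](CCCC)(CCCC)CCCC | intermediate
23 | seco C8 tert-butyldimethylsilyl ether, C10 triethylsilyl ether (6S,7S,8R,10R) | C=C1C(=O)O[C@H](/C=C(/C)I)[C@H]1[C@H](O[Si](C)(C)C(C)(C)C)C[C@@](C)(O[Si](CC)(CC)CC)/C=C\[Sn](CCCC)(CCCC)CCCC | intermediate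
24 | seco C4 Z-iodide, C2 Z-stannane, free C10 hydroxyl, C8 silyl ether (6S,7S,8R,10R) | C=C1C(=O)O[C@H](/C=C(/C)I)[C@H]1[C@H](O[Si](C)(C)C(C)(C)C)C[C@@](C)(O)/C=C\[Sn](CCCC)(CCCC)CCCC | intermediate
25 | carbon monoxide | [C-]#[O+] | starting material
26 | (1Z,4Z)-10-hydroxy-3-oxogermacra-1,4,11(13)-trien-12,6-olide 8-silyl ether, not isolated | C=C1C(=O)O[C@@H]2/C=C(/C)C(=O)/C=C\[C@](C)(O)C[C@@H](O[Si](C)(C)C(C)(C)C)[C@@H]12 | intermediate
27 | C8 silyl ether of the tricyclic hemiketal (3R,6R,7S,8R,10R) | C=C1C(=O)O[C@@H]2/C=C(/C)[C@@]3(O)C=C[C@@](C)(C[C@@H](O[Si](C)(C)C(C)(C)C)[C@@H]12)O3 | intermediate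
28 | tricyclic hemiketal with free C8 hydroxyl (3R,6R,7R,8R,10R) | C=C1C(=O)O[C@@H]2/C=C(/C)[C@@]3(O)C=C[C@@](C)(C[C@@H](O)[C@@H]12)O3 | intermediate
29 | (E)-but-2-enal | C/C=C/C=O | starting material
30 | 2,3-dibromobutanal (racemic), not isolated | CC(Br)C(Br)C=O | intermediate
31 | (Z)-2-bromobut-2-enal | C/C=C(\Br)C=O | intermediate
32 | (Z)-2-bromobut-2-en-1-ol | C/C=C(\Br)CO | intermediate
33 | dilithio derivative of 32 (lithium alkoxide, alkenyllithium), not isolated | C/C=C(\[Li])CO[Li] | intermediate
34 | (Z)-2-(hydroxymethyl)but-2-enoic acid | C/C=C(/CO)C(=O)O | intermediate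
35 | (Z)-2-(acetoxymethyl)but-2-enoic acid | C/C=C(/COC(C)=O)C(=O)O | intermediate
36 | mixed anhydride of 35 and 2,4,6-trichlorobenzoic acid, not isolated | C/C=C(/COC(C)=O)C(=O)OC(=O)c1c(Cl)cc(Cl)cc1Cl | intermediate
37 | CNP0256971.1 | C=C1C(=O)O[C@@H]2/C=C(/C)[C@@]3(O)C=C[C@@](C)(C[C@@H](OC(=O)/C(=C\C)COC(C)=O)[C@@H]12)O3 | target

## Step count

Total step count: 22.
Longest linear sequence: 13 steps (steps 6–17 and 22, from but-2-yn-1-ol).

## Steps most likely to fail

**1. Step 16.**
- Ring closure may be too slow. Oligomerisation, coupling before CO uptake or protodestannylation could then consume the substrate.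
- The fallback moves the ring closure from palladium to metathesis, and CO still supplies C3.
- It sets out from 24. Protodestannylation (TsOH·H2O, CH2Cl2, 0 °C) gives the C10 vinyl carbinol F1.
- An intermolecular carbonylative Stille coupling of the C4 iodide of F1 with tributyl(vinyl)stannane (Pd2(dba)3, AsPh3, CO, NMP) gives the open-chain divinyl ketone F2.
- Ring-closing metathesis (second-generation Hoveyda–Grubbs catalyst, toluene, high dilution) between the enone vinyl group and the C10 vinyl group then forms C1=C2.
- Metathesis is reversible and only the Z-enone 26 can be captured by the C10 hydroxyl, so the equilibrium should drain into 27, where the route is rejoined.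

**2. Step 13.**
- The acyl-substituted allylstannane may be too weak a nucleophile.
- The open transition state may give poor syn selectivity at C8.
- The Lewis acid may strip the tertiary silyl ether or the alkenyl tin group.
- The fallback uses a neutral closed-transition-state allylation followed by inversion, and it sets out from bromide 19 and aldehyde 9.
- An indium-mediated Barbier reaction (indium powder, THF/H2O, rt) should proceed through a chair transition state. It should again attack anti to the C6 substituent and give the C7/C8 anti product, the 8-epi alcohol F3.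
- Mitsunobu inversion with formic acid (PPh3, DIAD, toluene, 0 °C) gives the C8 formate F4 of natural configuration.
- Mild hydrolysis (KHCO3, MeOH/H2O, 0 °C) returns to 22.

**3. Step 12.**
- Tin may be transferred to the wrong allyl terminus (C7).
- The allylzinc may be lost by protonation, or by β-elimination with opening of the lactone.
- The fallback uses silicon instead of tin and installs it before the ring is closed. It sets out from 16.
- Commercial ethyl 2-[(trimethylsilyl)methyl]acrylate is saponified (LiOH, THF/H2O) to 2-[(trimethylsilyl)methyl]acrylic acid F5.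
- Steglich esterification of 16 with this acid gives the dienyl 2-[(trimethylsilyl)methyl]acrylate F6.
- Ring-closing metathesis (second-generation Grubbs catalyst) gives the 3-[(trimethylsilyl)methyl]butenolide F7, in which the position of silicon is unambiguous.
- A Hosomi–Sakurai reaction of F7 with aldehyde 9 (BF3·OEt2, CH2Cl2, −78 to −40 °C) follows the same open transition state and comes back to the route at 22.

## Further compounds

F1 | step 16 | seco C4 Z-iodide with C10 vinyl carbinol and C8 silyl ether | C=C1C(=O)O[C@H](/C=C(/C)I)[C@H]1[C@H](O[Si](C)(C)C(C)(C)C)C[C@@](C)(O)C=C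
F2 | step 16 | open-chain divinyl ketone (C3 carbonyl from CO, C2 vinyl, C10 vinyl carbinol) | C=C1C(=O)O[C@H](/C=C(/C)C(=O)C=C)[C@H]1[C@H](O[Si](C)(C)C(C)(C)C)C[C@@](C)(O)C=C
F3 | step 13 | 8-epi alcohol (C7/C8 anti) | C=C1C(=O)O[C@H](/C=C(/C)I)[C@H]1[C@@H](O)C[C@@](C)(O[Si](CC)(CC)CC)/C=C\[Sn](CCCC)(CCCC)CCCC
F4 | step 13 | C8 formate of natural configuration | C=C1C(=O)O[C@H](/C=C(/C)I)[C@H]1[C@H](OC=O)C[C@@](C)(O[Si](CC)(CC)CC)/C=C\[Sn](CCCC)(CCCC)CCCC
F5 | step 12 | 2-[(trimethylsilyl)methyl]acrylic acid | C=C(C[Si](C)(C)C)C(=O)O
F6 | step 12 | (3S,4Z)-5-iodohexa-1,4-dien-3-yl 2-[(trimethylsilyl)methyl]acrylate | C=C[C@H](OC(=O)C(=C)C[Si](C)(C)C)/C=C(/C)I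
F7 | step 12 | (5S)-5-[(1Z)-2-iodoprop-1-en-1-yl]-3-[(trimethylsilyl)methyl]furan-2(5H)-one | O=C1O[C@H](/C=C(/C)I)C=C1C[Si](C)(C)C
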